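**Retrosynthetic overview**
1. The target, a 6,8'-bicoumarin, is traced back through hydrogenolysis of a 7-O-benzyl ether and O-methylation of the two 4-hydroxyls to a 6,8'-bis(4-hydroxycoumarin).
2. Feature used: each lactone carbonyl carbon (C2, C2') lies between the ring oxygen (O1, O1') and C3 (C3'). Placed on O1 and O1' as diethylcarbamoyl groups, ortho to acetyl groups (acetyl C=O becomes C4/C4', acetyl CH3 becomes C3/C3'), they lack only the C2–C3 and C2'–C3' bonds.
3. Key disconnection: both C2–C3 bonds by base-induced oxygen-to-carbon carbamoyl shift, then both O1–C2 lactone bonds by acid. The two pyranone rings are formed last and together on the finished biaryl.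
4. The bis(2-acetylaryl carbamate) comes from a 2,6-dimethoxy/2',4'-dibenzyloxy biaryl: acetylation ortho to methyl on each ring, BCl3 cleavage of the benzyl ethers and of the acetyl-flanked methoxy group, re-benzylation of the one non-chelated phenol, carbamoylation.
5. The biaryl bond (C6–C8') comes from Suzuki coupling of 4-bromo-orcinol dibenzyl ether with the 2-boronic acid of orcinol dimethyl ether.

Key step: step 9

Remark: the target SMILES fixes no configuration at the hindered C6–C8' axis; the route is planned for the racemate, and every biaryl from compound 10 onward is a racemic atropisomer.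

**Route**

Step 1
Reactants: 1 orcinol (5-methylbenzene-1,3-diol)
Product: 2 1,3-bis(benzyloxy)-5-methylbenzene
Conditions: BnBr (2.3 equiv), K2CO3, DMF, 60 °C
Reagents that add atoms: benzyl bromide, BrCc1ccccc1
Why: Double Williamson etherification of both phenoxides, giving a ring with two equal ether donors for the bromination that follows.

Step 2
Reactants: 2 1,3-bis(benzyloxy)-5-methylbenzene
Product: 3 1,5-bis(benzyloxy)-2-bromo-3-methylbenzene
Conditions: NBS (1.0 equiv), MeCN, 0 °C to rt, dark
Reagents that add atoms: N-bromosuccinimide, O=C1CCC(=O)N1Br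
Why: Electrophilic aromatic bromination of a 3,5-dialkoxytoluene should go to the carbon para to one ether, ortho to the other and ortho to methyl (the future C6), since the site between the two benzyloxy groups is only ortho-activated and more crowded.

Step 3
Reactants: 4 1,3-dimethoxy-5-methylbenzene (orcinol dimethyl ether)
Product: 7 (2,6-dimethoxy-4-methylphenyl)boronic acid, via (2,6-dimethoxy-4-methylphenyl)lithium 5 (not isolated), via lithium (2,6-dimethoxy-4-methylphenyl)triisopropoxyborate 6 (not isolated)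
Conditions: n-BuLi, THF, 0 °C to rt; B(OiPr)3, −78 °C to rt; 1 M HCl
Reagents that add atoms: triisopropyl borate, CC(C)OB(OC(C)C)OC(C)C; water, O
Why: Directed ortho-lithiation occurs at the carbon between the two methoxy groups (the future C8'), and electrophilic borylation with acidic hydrolysis of the borate gives the boronic acid.

Step 4
Reactants: 3 1,5-bis(benzyloxy)-2-bromo-3-methylbenzene; 7 (2,6-dimethoxy-4-methylphenyl)boronic acid (1.8 equiv)
Product: 8 2',4'-bis(benzyloxy)-2,6-dimethoxy-4,6'-dimethyl-1,1'-biphenyl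
Conditions: Pd(OAc)2 (5 mol %), SPhos (10 mol %), K3PO4, PhMe/H2O (10:1), 100 °C
Reagents that add atoms: none
Why: Suzuki–Miyaura coupling in which the bulky, electron-rich biarylphosphine supports oxidative addition of the di-ortho-substituted bromide to zerovalent palladium and reductive elimination to the tetra-ortho-substituted biaryl, with excess boronic acid offsetting protodeboronation.

Step 5
Reactants: 8 2',4'-bis(benzyloxy)-2,6-dimethoxy-4,6'-dimethyl-1,1'-biphenyl; 9 acetic acid (3 equiv)
Product: 10 1,1'-[2',4'-bis(benzyloxy)-2,6-dimethoxy-4,6'-dimethyl-1,1'-biphenyl-3,5'-diyl]di(ethan-1-one)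
Conditions: AcOH, (CF3CO)2O, CH2Cl2, 0 °C to rt
Reagents that add atoms: none
Why: Friedel–Crafts acylation by acetyl trifluoroacetate should place one acetyl on each ring ortho to methyl, because the two open sites of the dimethoxy ring are equivalent, the open site of the dibenzyloxy ring ortho to methyl is para to an ether oxygen, each ring is deactivated after one acylation, and the metal-free medium spares the benzyl ethers.

Step 6
Reactants: 10 1,1'-[2',4'-bis(benzyloxy)-2,6-dimethoxy-4,6'-dimethyl-1,1'-biphenyl-3,5'-diyl]di(ethan-1-one)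
Product: 11 1,1'-(2,2',4'-trihydroxy-6-methoxy-4,6'-dimethyl-1,1'-biphenyl-3,5'-diyl)di(ethan-1-one)
Conditions: BCl3 (6 equiv), pentamethylbenzene (4 equiv), CH2Cl2, −78 to 0 °C; aq. NaHCO3
Reagents that add atoms: none
Why: BCl3 ether cleavage should remove both benzyl groups (benzyl cation trapped by pentamethylbenzene) and the one methoxy group ortho to an acetyl through a six-membered boron chelate, while the non-chelated methoxy group para to the acetyl (the future 7'-OMe) is not attacked.

Step 7
Reactants: 11 1,1'-(2,2',4'-trihydroxy-6-methoxy-4,6'-dimethyl-1,1'-biphenyl-3,5'-diyl)di(ethan-1-one)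
Product: 12 1,1'-[2'-(benzyloxy)-2,4'-dihydroxy-6-methoxy-4,6'-dimethyl-1,1'-biphenyl-3,5'-diyl]di(ethan-1-one)
Conditions: BnBr (1.05 equiv), K2CO3 (1.2 equiv), acetone, 40 °C
Reagents that add atoms: benzyl bromide, BrCc1ccccc1
Why: Chemoselective Williamson benzylation, since only the 2'-hydroxyl is para to its acetyl and free of an intramolecular hydrogen bond, as in the selective 4-O-alkylation of 2,4-dihydroxyacetophenones.

Step 8
Reactants: 12 1,1'-[2'-(benzyloxy)-2,4'-dihydroxy-6-methoxy-4,6'-dimethyl-1,1'-biphenyl-3,5'-diyl]di(ethan-1-one); 13 diethylcarbamoyl chloride (3 equiv)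
Product: 14 3,5'-diacetyl-2'-(benzyloxy)-6-methoxy-4,6'-dimethyl-1,1'-biphenyl-2,4'-diyl bis(diethylcarbamate)
Conditions: ClCONEt2, K2CO3, MeCN, 80 °C
Reagents that add atoms: none
Why: O-Carbamoylation of the two remaining acetyl-flanked phenols by nucleophilic acyl substitution, with a carbonate base too weak to enolize the ketones and start the carbamoyl shift early.

Step 9
Reactants: 14 3,5'-diacetyl-2'-(benzyloxy)-6-methoxy-4,6'-dimethyl-1,1'-biphenyl-2,4'-diyl bis(diethylcarbamate)
Product: 16 7-(benzyloxy)-4,4'-dihydroxy-7'-methoxy-5,5'-dimethyl-6,8'-bicoumarin, via bis(β-ketoamide) bisphenol 15 (not isolated)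
Conditions: NaH (6 equiv), THF, 66 °C; then THF distilled off, TFA, PhMe, 70 °C, same flask
Reagents that add atoms: none
Why: NaH deprotonates each acetyl CH3 and the enolate carbon attacks the ortho carbamate carbonyl through a six-membered cyclic transition state, expelling the aryloxide and forming C2–C3 and C2'–C3'; a further deprotonation of each β-ketoamide makes the shift irreversible. On acidification each phenol oxygen adds to its amide carbonyl in a 6-exo-trig closure and diethylamine is lost, giving the two 4-hydroxy-2-pyranone rings. The closest known reaction is the carbamoyl Baker–Venkataraman rearrangement of 2-acetylaryl carbamates with acid lactonization to 4-hydroxycoumarins, here run twice in one molecule. No stereocenter is created and the existing biaryl axis is not touched. The step needs chemoselectivity only, which the substrate secures: each enolate can reach only its own ortho carbamate, the hindered carbamate beside the axis is attacked intramolecularly, and the benzyl and methyl ethers are inert to NaH. TFA diluted in toluene at moderate temperature should spare the benzyl ether, which sits on an acyl-deactivated ring.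

Step 10
Reactants: 16 7-(benzyloxy)-4,4'-dihydroxy-7'-methoxy-5,5'-dimethyl-6,8'-bicoumarin
Product: 17 7-(benzyloxy)-4,4',7'-trimethoxy-5,5'-dimethyl-6,8'-bicoumarin
Conditions: Me2SO4 (2.5 equiv), K2CO3, acetone, 56 °C
Reagents that add atoms: dimethyl sulfate, COS(=O)(=O)OC
Why: O-Alkylation of the two 4-hydroxycoumarin anions (vinylogous carboxylates) with the hard electrophile dimethyl sulfate should give the 4-methoxy-2-pyranones, the standard methylation of 4-hydroxy-5-methylcoumarins, while the benzyl ether is untouched.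

Step 11
Reactants: 17 7-(benzyloxy)-4,4',7'-trimethoxy-5,5'-dimethyl-6,8'-bicoumarin
Product: 18 7-hydroxy-4,4',7'-trimethoxy-5,5'-dimethyl-6,8'-bicoumarin (CNP0113839.0)
Conditions: H2 (1 atm), 10% Pd/C, EtOAc/MeOH, rt
Reagents that add atoms: none
Why: Catalytic hydrogenolysis of the benzyl aryl ether, under which the push–pull C3–C4 double bonds of the 4-methoxycoumarins, the lactones and the methyl ethers should not react at 1 atm and room temperature.

**Compound list**
1 | orcinol (5-methylbenzene-1,3-diol) | Cc1cc(O)cc(O)c1 | starting material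
2 | 1,3-bis(benzyloxy)-5-methylbenzene | Cc1cc(OCc2ccccc2)cc(OCc2ccccc2)c1 | intermediate
3 | 1,5-bis(benzyloxy)-2-bromo-3-methylbenzene | Cc1cc(OCc2ccccc2)cc(OCc2ccccc2)c1Br | intermediate
4 | 1,3-dimethoxy-5-methylbenzene | COc1cc(C)cc(OC)c1 | starting material
5 | (2,6-dimethoxy-4-methylphenyl)lithium | [Li]c1c(OC)cc(C)cc1OC | intermediate
6 | lithium (2,6-dimethoxy-4-methylphenyl)triisopropoxyborate | [Li+].COc1cc(C)cc(OC)c1[B-](OC(C)C)(OC(C)C)OC(C)C | intermediate
7 | (2,6-dimethoxy-4-methylphenyl)boronic acid | COc1cc(C)cc(OC)c1B(O)O | intermediate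
8 | 2',4'-bis(benzyloxy)-2,6-dimethoxy-4,6'-dimethyl-1,1'-biphenyl | COc1cc(C)cc(OC)c1-c1c(C)cc(OCc2ccccc2)cc1OCc1ccccc1 | intermediate
9 | acetic acid | CC(=O)O | starting material
10 | 1,1'-[2',4'-bis(benzyloxy)-2,6-dimethoxy-4,6'-dimethyl-1,1'-biphenyl-3,5'-diyl]di(ethan-1-one) | COc1cc(C)c(C(C)=O)c(OC)c1-c1c(C)c(C(C)=O)c(OCc2ccccc2)cc1OCc1ccccc1 | intermediate
11 | 1,1'-(2,2',4'-trihydroxy-6-methoxy-4,6'-dimethyl-1,1'-biphenyl-3,5'-diyl)di(ethan-1-one) | COc1cc(C)c(C(C)=O)c(O)c1-c1c(C)c(C(C)=O)c(O)cc1O | intermediate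
12 | 1,1'-[2'-(benzyloxy)-2,4'-dihydroxy-6-methoxy-4,6'-dimethyl-1,1'-biphenyl-3,5'-diyl]di(ethan-1-one) | COc1cc(C)c(C(C)=O)c(O)c1-c1c(C)c(C(C)=O)c(O)cc1OCc1ccccc1 | intermediate
13 | diethylcarbamoyl chloride | CCN(CC)C(Cl)=O | starting material
14 | 3,5'-diacetyl-2'-(benzyloxy)-6-methoxy-4,6'-dimethyl-1,1'-biphenyl-2,4'-diyl bis(diethylcarbamate) | CCN(CC)C(=O)Oc1c(C(C)=O)c(C)cc(OC)c1-c1c(C)c(C(C)=O)c(OC(=O)N(CC)CC)cc1OCc1ccccc1 | intermediate
15 | 3,3'-[2'-(benzyloxy)-2,4'-dihydroxy-6-methoxy-4,6'-dimethyl-1,1'-biphenyl-3,5'-diyl]bis(N,N-diethyl-3-oxopropanamide) | CCN(CC)C(=O)CC(=O)c1c(C)cc(OC)c(c1O)-c1c(C)c(C(=O)CC(=O)N(CC)CC)c(O)cc1OCc1ccccc1 | intermediate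
16 | 7-(benzyloxy)-4,4'-dihydroxy-7'-methoxy-5,5'-dimethyl-6,8'-bicoumarin | Cc1cc(OC)c(c2oc(=O)cc(O)c12)-c1c(C)c2c(O)cc(=O)oc2cc1OCc1ccccc1 | intermediate
17 | 7-(benzyloxy)-4,4',7'-trimethoxy-5,5'-dimethyl-6,8'-bicoumarin | Cc1cc(OC)c(c2oc(=O)cc(OC)c12)-c1c(C)c2c(OC)cc(=O)oc2cc1OCc1ccccc1 | intermediate
18 | 7-hydroxy-4,4',7'-trimethoxy-5,5'-dimethyl-6,8'-bicoumarin (CNP0113839.0) | COc1cc(C)c2c(OC)cc(=O)oc2c1-c1c(O)cc2oc(=O)cc(OC)c2c1C | target

**Step count**
Total: 11 steps. Longest linear sequence: 10 steps (orcinol through steps 1, 2, 4, 5, 6, 7, 8, 9, 10, 11); the boronic acid branch is 1 step.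

**Steps most likely to fail, with fallbacks**

Step 9. The second carbamoyl shift, at the carbamate wedged beside the biaryl axis, may stall, or the benzyl ether may be partly lost by acidolysis during lactonization. Fallback: setting out from 12, the lactone carbonyls are delivered intermolecularly by Claisen condensation with diethyl carbonate (NaH, (EtO)2CO, PhMe, 110 °C). This should give diethyl 3,3'-[2'-(benzyloxy)-2,4'-dihydroxy-6-methoxy-4,6'-dimethyl-1,1'-biphenyl-3,5'-diyl]bis(3-oxopropanoate) F1, which lactonizes on acidic work-up with loss of ethanol and rejoins the route at 16, without any hot TFA.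

Step 4. Protodeboronation of the 2,6-dimethoxyarylboronic acid may outrun transmetalation to the hindered arylpalladium species, leaving unreacted bromide. Fallback: setting out from 4 and 3, the aryllithium 5 is made as in step 3 and transmetalated with ZnCl2 in THF to (2,6-dimethoxy-4-methylphenyl)zinc chloride F2. Negishi coupling of F2 with 3 (Pd2(dba)3, RuPhos, THF, 70 °C) comes back to the route at 8.

Step 5. Acid-promoted benzyl migration or cleavage on the electron-rich rings, or a halt after the first acylation, may erode the double acetylation. Fallback: setting out from 8, Vilsmeier–Haack diformylation (POCl3, DMF, 60 °C; aq. NaOAc) should give 2',4'-bis(benzyloxy)-2,6-dimethoxy-4,6'-dimethyl-1,1'-biphenyl-3,5'-dicarbaldehyde F3. Addition of MeMgBr (THF, 0 °C) gives 1,1'-[2',4'-bis(benzyloxy)-2,6-dimethoxy-4,6'-dimethyl-1,1'-biphenyl-3,5'-diyl]di(ethan-1-ol) F4 as a diastereomer mixture of no consequence, and oxidation with Dess–Martin periodinane in CH2Cl2 comes back to the route at 10.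

**Further compounds**
F1 | step 9 | diethyl 3,3'-[2'-(benzyloxy)-2,4'-dihydroxy-6-methoxy-4,6'-dimethyl-1,1'-biphenyl-3,5'-diyl]bis(3-oxopropanoate) | CCOC(=O)CC(=O)c1c(C)cc(OC)c(c1O)-c1c(C)c(C(=O)CC(=O)OCC)c(O)cc1OCc1ccccc1
F2 | step 4 | (2,6-dimethoxy-4-methylphenyl)zinc chloride | COc1cc(C)cc(OC)c1[Zn]Cl
F3 | step 5 | 2',4'-bis(benzyloxy)-2,6-dimethoxy-4,6'-dimethyl-1,1'-biphenyl-3,5'-dicarbaldehyde | COc1cc(C)c(C=O)c(OC)c1-c1c(C)c(C=O)c(OCc2ccccc2)cc1OCc1ccccc1
F4 | step 5 | 1,1'-[2',4'-bis(benzyloxy)-2,6-dimethoxy-4,6'-dimethyl-1,1'-biphenyl-3,5'-diyl]di(ethan-1-ol), diastereomer mixture | COc1cc(C)c(C(C)O)c(OC)c1-c1c(C)c(C(C)O)c(OCc2ccccc2)cc1OCc1ccccc1
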